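**Strategy.** The heptane chain is numbered C1–C7 (OH on C3, OAc on C5). Everything rests on forming C3–C4 by an acetoxy-Prins cyclisation. The feature exploited is that C7 is benzylic (bonded to a guaiacyl ring): the C3 oxygen can be tied to C7 as a 2-aryloxane and released later by hydrogenolysis. An (S)-1-arylbut-3-en-1-ol (C4–C7) and a 3-arylpropanal (C1–C3) condense to an oxocarbenium ion; its chair cyclisation forms C3–C4, sets C3 and C5 from the one benzylic stereocentre and installs the acetate at C5. The all-cis oxane is the masked 3,5-anti diol monoacetate; cleaving the benzylic C7–O bond erases the relay stereocentre and gives the target.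

Key step: step 5

Remark on the chemistry: the target is read as the (3S,5S), 3,5-anti isomer. Heptane locants are those defined above; ring locants are marked "oxane". Vanillin and dihydroconiferyl alcohol are taken as commercial. Both phenols are carried as benzyl carbonates, which are electron-withdrawing during step 5 and are removed in the same hydrogenolysis that opens the ring.

**Step 1**
Reactants: 1 vanillin (4-hydroxy-3-methoxybenzaldehyde)
Product: 2 benzyl 4-formyl-2-methoxyphenyl carbonate
Conditions: CbzCl, Et3N, CH2Cl2, 0 °C → rt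
Reagents that add atoms: benzyl chloroformate, O=C(Cl)OCc1ccccc1
Why: O-acylation of the phenol by a chloroformate (carbonate formation), to which the aldehyde is inert.

**Step 2**
Reactants: 2 benzyl 4-formyl-2-methoxyphenyl carbonate
Product: 3 benzyl 4-[(1S)-1-hydroxybut-3-en-1-yl]-2-methoxyphenyl carbonate
Conditions: (S)-BINOL (20 mol%), Ti(OiPr)4 (10 mol%), 4 Å MS, allylSnBu3, CH2Cl2, –20 °C; aq. NaHCO3
Reagents that add atoms: allyltributylstannane, C=CC[Sn](CCCC)(CCCC)CCCC
Why: Keck asymmetric allylation: the (S)-BINOL–titanium Lewis acid should direct the allylstannane to the Si face of the aryl aldehyde, which sets the (S)-carbinol, and the neutral medium spares the aryl carbonate.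

**Step 3**
Reactants: 4 dihydroconiferyl alcohol [4-(3-hydroxypropyl)-2-methoxyphenol]
Product: 5 benzyl 4-(3-hydroxypropyl)-2-methoxyphenyl carbonate
Conditions: CbzCl (1.1 equiv), 1 M aq. NaOH (1.1 equiv), CH2Cl2, 0 °C
Reagents that add atoms: benzyl chloroformate, O=C(Cl)OCc1ccccc1
Why: Schotten–Baumann acylation: only the phenol is ionised by aqueous hydroxide, so the phenoxide takes the chloroformate and the primary alcohol stays free.

**Step 4**
Reactants: 5 benzyl 4-(3-hydroxypropyl)-2-methoxyphenyl carbonate
Product: 6 benzyl 2-methoxy-4-(3-oxopropyl)phenyl carbonate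
Conditions: TEMPO (10 mol%), PhI(OAc)2, CH2Cl2, rt
Reagents that add atoms: none
Why: TEMPO/(diacetoxyiodo)benzene oxidation (oxoammonium cycle) should take the primary alcohol to the aldehyde and stop there under neutral conditions that the carbonate tolerates.

**Step 5**
Reactants: 3 benzyl 4-[(1S)-1-hydroxybut-3-en-1-yl]-2-methoxyphenyl carbonate; 6 benzyl 2-methoxy-4-(3-oxopropyl)phenyl carbonate
Product: 9 (2S,4R,6S)-2-[4-(benzyloxycarbonyloxy)-3-methoxyphenyl]-6-{2-[4-(benzyloxycarbonyloxy)-3-methoxyphenyl]ethyl}oxan-4-yl acetate, via oxocarbenium ion 7 (not isolated), via oxan-4-yl cation 8 (not isolated)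
Conditions: BF3·OEt2, AcOH, TMSOAc, CH2Cl2, 0 °C → rt
Reagents that add atoms: acetic acid, CC(=O)O; trimethylsilyl acetate, CC(=O)O[Si](C)(C)C (both feed the same acetate pool)
Why: Acetoxy-Prins cyclisation, a known reaction type for 2,6-cis-4-acyloxyoxanes: 3 and 6 condense under BF3 to the (E)-oxocarbenium ion 7, the terminal alkene carbon (future C4, oxane C5) adds to the oxocarbenium carbon (future C3, oxane C6) to give the secondary oxan-4-yl cation 8, and acetate captures 8. The oxane closes in a 6-endo-trig mode through a chair transition state. The stereocentre at oxane C6 (heptane C3) is controlled by the benzylic stereocentre of 3, because the aryl group and the arylethyl chain both sit equatorial on the chair of the (E)-oxocarbenium ion, which gives the 2,6-cis ring. The stereocentre at oxane C4 (heptane C5) follows from equatorial capture of 8 by acetate, so the all-cis (2S,4R,6S) oxane should result, which corresponds to the 3,5-anti pattern of the target. The step needs ring closure to outrun 2-oxonia-Cope allyl transfer and benzylic ionisation (both would erode the ee and exchange side chains) and Friedel–Crafts capture of 7 by the arene; the acyloxy (carbonate) groups in place of donating phenol oxygens on both guaiacyl rings, TMSOAc as water scavenger and the low temperature are meant to secure this.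

**Step 6**
Reactants: 9 (2S,4R,6S)-2-[4-(benzyloxycarbonyloxy)-3-methoxyphenyl]-6-{2-[4-(benzyloxycarbonyloxy)-3-methoxyphenyl]ethyl}oxan-4-yl acetate
Product: 11 (3S,5S)-3-hydroxy-1,7-bis(4-hydroxy-3-methoxyphenyl)heptan-5-yl acetate, via oxane bisphenol 10 (not isolated)
Conditions: H2 (4 bar), Pd(OH)2/C, EtOAc–AcOH 4:1, rt → 40 °C
Reagents that add atoms: none
Why: Catalytic hydrogenolysis: the two benzyl carbonates should fall to the phenols (toluene and CO2) to give 10, whose benzylic oxane C2–O1 bond, now activated by the para-hydroxy group as in guaiacyl furanoid lignans, is then cleaved on palladium, which turns oxane C2 into the C7 methylene, frees the C3 hydroxyl and leaves C3 and C5 untouched (an acetyl shift between O3 and O5 would be degenerate, since the underlying anti diol is C2-symmetric).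

**Compound list**

1 | vanillin (4-hydroxy-3-methoxybenzaldehyde) | COc1cc(C=O)ccc1O | starting material
2 | benzyl 4-formyl-2-methoxyphenyl carbonate | COc1cc(C=O)ccc1OC(=O)OCc1ccccc1 | intermediate
3 | benzyl 4-[(1S)-1-hydroxybut-3-en-1-yl]-2-methoxyphenyl carbonate | C=CC[C@H](O)c1ccc(OC(=O)OCc2ccccc2)c(OC)c1 | intermediate
4 | dihydroconiferyl alcohol, 4-(3-hydroxypropyl)-2-methoxyphenol | COc1cc(CCCO)ccc1O | starting material
5 | benzyl 4-(3-hydroxypropyl)-2-methoxyphenyl carbonate | COc1cc(CCCO)ccc1OC(=O)OCc1ccccc1 | intermediate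
6 | benzyl 2-methoxy-4-(3-oxopropyl)phenyl carbonate | COc1cc(CCC=O)ccc1OC(=O)OCc1ccccc1 | intermediate
7 | (E)-oxocarbenium ion from 3 and 6 | C=CC[C@@H](c1ccc(OC(=O)OCc2ccccc2)c(OC)c1)/[O+]=C/CCc1ccc(OC(=O)OCc2ccccc2)c(OC)c1 | intermediate
8 | 2,6-cis-2-aryl-6-(arylethyl)oxan-4-yl cation | COc1cc(CC[C@H]2C[CH+]C[C@@H](c3ccc(OC(=O)OCc4ccccc4)c(OC)c3)O2)ccc1OC(=O)OCc1ccccc1 | intermediate
9 | (2S,4R,6S)-2-[4-(benzyloxycarbonyloxy)-3-methoxyphenyl]-6-{2-[4-(benzyloxycarbonyloxy)-3-methoxyphenyl]ethyl}oxan-4-yl acetate | COc1cc(CC[C@H]2C[C@@H](OC(C)=O)C[C@@H](c3ccc(OC(=O)OCc4ccccc4)c(OC)c3)O2)ccc1OC(=O)OCc1ccccc1 | intermediate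
10 | (2S,4R,6S)-2-(4-hydroxy-3-methoxyphenyl)-6-[2-(4-hydroxy-3-methoxyphenyl)ethyl]oxan-4-yl acetate | COc1cc(CC[C@H]2C[C@@H](OC(C)=O)C[C@@H](c3ccc(O)c(OC)c3)O2)ccc1O | intermediate
11 | (3S,5S)-3-hydroxy-1,7-bis(4-hydroxy-3-methoxyphenyl)heptan-5-yl acetate | COc1cc(CC[C@H](O)C[C@H](CCc2ccc(O)c(OC)c2)OC(C)=O)ccc1O | target

**Totals.** Total step count: 6. Longest linear sequence: 4 steps (1 → 2 → 5 → 6, or 3 → 4 → 5 → 6).

**Steps most likely to fail**

First, step 5. Allyl transfer by 2-oxonia-Cope rearrangement and ionisation at the benzylic carbon could compete with ring closure, which would lower the ee and exchange the side chains. Capture of the oxanyl cation by acetate could also lose out to elimination or fluoride capture. The fallback makes the same C3–C4 bond by an aldol reaction without cationic intermediates and sets out from aldehyde 6. Commercial zingerone would be benzylated (BnBr, K2CO3, acetone) to 4-(4-benzyloxy-3-methoxyphenyl)butan-2-one F1. Its kinetic boron enolate ((–)-Ipc2BCl, Et3N, Et2O, –78 °C; the reagent enantiomer expected to direct Re-face addition, to be confirmed on the adduct) would add to 6 in a reagent-controlled boron aldol to give benzyl 4-[(3S)-7-(4-benzyloxy-3-methoxyphenyl)-3-hydroxy-5-oxoheptyl]-2-methoxyphenyl carbonate F2. Evans–Saksena reduction (Me4NBH(OAc)3, MeCN–AcOH, –30 °C) would give the anti diol benzyl 4-[(3S,5S)-7-(4-benzyloxy-3-methoxyphenyl)-3,5-dihydroxyheptyl]-2-methoxyphenyl carbonate F3. Hydrogenolysis (H2, Pd/C, EtOAc) would give (3S,5S)-1,7-bis(4-hydroxy-3-methoxyphenyl)heptane-3,5-diol F4, whose two carbinols are homotopic. MeC(OMe)3 and catalytic CSA would close the cyclic orthoacetate (4S,6S)-4,6-bis[2-(4-hydroxy-3-methoxyphenyl)ethyl]-2-methoxy-2-methyl-1,3-dioxane F5, and aqueous AcOH would open it to the monoacetate. The fallback comes back to the route at target 11.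

Second, step 6. Cleavage of the cyclic benzylic C–O bond could be incomplete, so that the reaction stops at the oxane stage after loss of the carbonates. The fallback sets out from 9 and separates the two events. Mild hydrogenolysis (H2 1 bar, Pd/C, EtOAc) would remove only the carbonates and 10 would be isolated. Ionic hydrogenation (Et3SiH, TFA, CH2Cl2, 0 °C) would then open the ring by ionisation of the p-hydroxybenzylic ether and hydride capture of the cation. It comes back at 11 and makes no compound outside the list.

Third, step 2. Facial discrimination by the titanium catalyst could be insufficient, turnover could be slow on this ester-bearing aldehyde, or the carbonate could be lost by alkoxide exchange. The fallback replaces catalysis by stoichiometric reagent control: Brown allylboration of 2 with (–)-B-allyldiisopinocampheylborane (Et2O, –78 °C, buffered perborate work-up), which adds through a closed chair transition state to the Si face. It sets out from 2, comes back at 3 and makes no compound outside the list.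

**Further compounds**

F1 | step 5 | 4-(4-benzyloxy-3-methoxyphenyl)butan-2-one | CC(=O)CCc1ccc(OCc2ccccc2)c(OC)c1
F2 | step 5 | benzyl 4-[(3S)-7-(4-benzyloxy-3-methoxyphenyl)-3-hydroxy-5-oxoheptyl]-2-methoxyphenyl carbonate | COc1cc(CC[C@H](O)CC(=O)CCc2ccc(OCc3ccccc3)c(OC)c2)ccc1OC(=O)OCc1ccccc1
F3 | step 5 | benzyl 4-[(3S,5S)-7-(4-benzyloxy-3-methoxyphenyl)-3,5-dihydroxyheptyl]-2-methoxyphenyl carbonate | COc1cc(CC[C@H](O)C[C@@H](O)CCc2ccc(OCc3ccccc3)c(OC)c2)ccc1OC(=O)OCc1ccccc1
F4 | step 5 | (3S,5S)-1,7-bis(4-hydroxy-3-methoxyphenyl)heptane-3,5-diol | COc1cc(CC[C@H](O)C[C@@H](O)CCc2ccc(O)c(OC)c2)ccc1O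
F5 | step 5 | (4S,6S)-4,6-bis[2-(4-hydroxy-3-methoxyphenyl)ethyl]-2-methoxy-2-methyl-1,3-dioxane | COc1cc(CC[C@H]2C[C@H](CCc3ccc(O)c(OC)c3)OC(C)(OC)O2)ccc1O
F0 | step 6 | none | none
F0 | step 2 | none | none
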